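1. Amounts first: teal and blue both start with 2.28 M of second end groups, and teal has twice the first end groups of blue. Links need first end groups, yet blue's link share at 4.00 h is 27.0 %, and teal's at 4.00 h, with the richer charge of first end groups, is 18.8 %, lower.

| flask | first end groups | second end groups | remark | time |
|---|---|---|---|---|
| teal | 2.4 M | 2.28 M | run made earlier |  |
| blue | 1.2 M | 2.28 M | run made earlier |  |
| alder | 2.4 M | 2.28 M | a single well-mixed tank run continuously and read at steady state, 40.0 h in it on average |  |
| larch | 2.4 M | 2.28 M | a closed flask charged with all of it at once and left for 4.0 h | 4.0 h |
| oak | 2.4 M | 2.28 M | one stirred flow tank at steady state, fed with the mixture as stated, mean residence time 4.0 h |  |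
| birch | 2.4 M | 2.28 M (fed, over 3.20 h) | a stirred flask in which second end groups is dosed at a steady rate over 3.20 h without added volume, worked up at 4.0 h | 4.0 h |

| run | time / h | links / % | rings / % |
|---|---|---|---|
| teal | 0.500 | 17.3 | 63.9 |
| teal | 1.00 | 17.9 | 76.7 |
| teal | 1.50 | 17.7 | 77.2 |
| teal | 2.50 | 18.3 | 76.8 |
| teal | 3.00 | 18.1 | 76.7 |
| teal | 4.00 | 17.9 | 77.4 |
| blue | 0.333 | 20.5 | 51.4 |
| blue | 0.500 | 23.1 | 61.2 |
| blue | 0.667 | 25.0 | 66.5 |
| blue | 1.00 | 25.7 | 71.7 |
| blue | 1.50 | 26.8 | 72.8 |
| blue | 2.50 | 26.9 | 72.4 |
| blue | 4.00 | 26.9 | 72.9 |

(readings scatter by 0.3 percentage points)

- the stated concentrations are those of everything mixed, before any reaction; amounts are the same in each set-up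
- on the list of suspects stand: first end groups + second end groups -> links; first end groups + second end groups -> rings
- the feed brings no volume worth counting
- the earlier runs were made in a closed, stirred flask

- the set-up with the highest share of links in all that became links or rings, at the outlet or at the end ("none" if the first two lie within 2 percentage points) (alder / larch / oak / birch / none)
- share of links in all that became links or rings, at the outlet or at the end, alder
- share of links in all that became links or rings, at the outlet or at the end, larch
- share of links in all that became links or rings, at the outlet or at the end, oak
- share of links in all that became links or rings, at the outlet or at the end, birch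

2. The two ends clear this up. At 1.00 h teal's links and rings add to 94.6 % of the first end groups charged, and its second end groups were charged at 95.0 % of them, the same within the scatter, so in teal the second end groups are used up by then and are its limiting reagent, while blue still holds 1.08 M when its first end groups are used.

3. I therefore take links over rings, as rates, to be the second end groups standing divided by one constant, with first end groups cancelling. I call this constant the even amount, K: the amount of second end groups at which links and rings form equally fast. Blue's mean amount and final ratio read K as 4.56 M.

4. Running second end groups from the charge B down to zero gives a share of 1 − (K/B) ln(1 + B/K), which is 18.9 %. Teal, a different run, reads 18.8 %, and larch repeats teal's charge, so I expect 18.9 % there.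

5. In a stirred tank everything forms at the outlet amount b, so the share is b/(b + K). Teal's 1.00 h is shorter than oak's 4.0 h, so b lies far below K, and alder's 40.0 h is longer still. Birch doses over 3.20 h, longer than that hour, so its amount stays low too. Larch should lead.

6. The forecast names larch: larch 18.9 %, oak 1.5 %, alder 0.2 %, birch 0.2 %, on the ground that “Link share falls as second end groups deplete”.

7. The flasks give larch first: larch 19.0 %, oak 1.66 %, birch 0.0272 %, alder 0.00607 %.

    first end groups + second end groups → links (k = 1.70 × 10⁻⁴ M⁻¹ s⁻¹)
    first end groups + second end groups → rings, rate k2*[first end groups] as long as [second end groups] is above zero (k = 7.70 × 10⁻⁴ s⁻¹)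

8. In larch at the charged amounts, the link step alone gives first end groups a half-life of 0.50 h, against 0.250 h by the ring step, shorter, so links begin at half the pace of rings. In oak, the even amount of 4.56 M and the share of 1.66 % put about 0.0770 M of second end groups at the outlet, and links stand at 1.52 % of the first end groups charged.

The runs stem from a simulated flask for an exercise; scatter was added.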